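**Retrosynthetic overview**

1. Target 24 ⇒ bis-angelate 22 (late allylic oxidation of the isopropenyl group to the enal) ⇒ diol 21 (double angeloylation) ⇒ saturated lactone 17 (lactone α-methylenation; C1–C2 oxirane from a C1 aldehyde by sulfur-ylide methylene transfer).
2. cis-γ-Lactone and 9α-OH ⇒ C8=C9 olefin acid 12: CH2OH-directed α-epoxidation, then anti opening at C8 by the C12 acid.
3. C7–C11 bond ⇒ Ireland–Claisen rearrangement of the C9 β-acetate of 8 (C9→C7 chirality transfer).
4. Cyclohexene 7 ⇒ amine-catalysed enantioselective endo Diels–Alder of enone ester 3 with dienyl acetate 6 (sets C5, C6, C9 and the quaternary C10 in one step).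
5. Ring order: carbocycle (step 3) → butyrolactone (step 7) → oxirane (step 9).

Assumption: atoms carry the elemane numbering of the target (ring C5–C10; C10 bears the C14 methyl and C1; C5 bears C4; lactone C7–C11–C12(=O)–O–C8); β is the ring face of the C10 methyl, α the other face; the cinchona-derived amine that gives the enantiomer drawn is used in step 3.

**Step 1**
Reactants: 1 methylglyoxal (2-oxopropanal); 2 ethyl 2-(triphenylphosphoranylidene)propanoate
Product: 3 ethyl (E)-2-methyl-4-oxopent-2-enoate
Conditions: 40% aq. 1, CH2Cl2, rt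
Reagents that add atoms: none
Why: Wittig olefination with the stabilised α-methyl ylide is aldehyde-selective and E-selective, which places the acetyl group cis to the C-methyl group as the cycloaddition requires.

**Step 2**
Reactants: 4 (1E,3E)-buta-1,3-diene-1,4-diyl diacetate
Product: 6 (1E,3E)-4-(tert-butyldimethylsilyloxy)buta-1,3-dien-1-yl acetate, via potassium dienolate 5 (not isolated)
Conditions: KOtBu (1.0 equiv), THF, −78 °C; then TBSCl, −78 → 0 °C
Reagents that add atoms: tert-butyldimethylsilyl chloride, CC(C)(C)[Si](C)(C)Cl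
Why: Acyl transfer to tert-butoxide cleaves one enol acetate (the dienolate formed deactivates the second ester), and O-silylation of the enolate keeps the (E,E) geometry and gives the unsymmetrical 1-acyloxy-4-silyloxy diene (enolate trapping).

**Step 3**
Reactants: 3 ethyl (E)-2-methyl-4-oxopent-2-enoate; 6 (1E,3E)-4-(tert-butyldimethylsilyloxy)buta-1,3-dien-1-yl acetate
Product: 7 ethyl 6-acetyl-2-acetoxy-5-(tert-butyldimethylsilyloxy)-1-methylcyclohex-3-ene-1-carboxylate (C7=C8 cyclohexene; 5β-acetyl; 6β-OTBS; 9β-OAc; 10β-methyl; 10α-CO2Et)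
Conditions: 9-amino-9-deoxy-epi-quinine or 9-amino-9-deoxy-epi-quinidine (20 mol %; the pseudoenantiomer that gives the drawn configuration), 2-fluorobenzoic acid (40 mol %), toluene, −20 → 0 °C
Reagents that add atoms: none
Why: Proposed new method: an enantioselective primary-amine (iminium) catalysed Diels–Alder reaction of a β,β-disubstituted, ester-activated enone with a 1-acyloxy-4-silyloxy diene; condensation of the amine with the methyl ketone gives a ketiminium whose β-carbon (C10) pairs with the diene terminus remote from the stronger silyloxy donor (C9); the endo transition state puts the acetyl group and the cis β-methyl on the face of both diene oxygens and the ester on the other face, so C5, C6, C9 and the quaternary C10 follow from the E geometries, while the protonated quinuclidine–carboxylate pair blocks one enone face; the closest known reactions are amine-catalysed Diels–Alder reactions of simple enones and cinchona-amine iminium activation of acyclic enones.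

**Step 4**
Reactants: 7 the Diels–Alder adduct
Product: 8 ethyl 2-acetoxy-5-(tert-butyldimethylsilyloxy)-1-methyl-6-(prop-1-en-2-yl)cyclohex-3-ene-1-carboxylate (5β-isopropenyl; other centres as in 7)
Conditions: Zn, CH2Br2, TiCl4, THF/CH2Cl2, 0 °C → rt
Reagents that add atoms: dibromomethane, BrCBr
Why: Takai–Lombardo methylenation is non-basic and ketone-selective, so the methyl ketone becomes the isopropenyl group without β-elimination of the C6 silyloxy group, epimerisation at C5 or attack on the ester and acetate.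

**Step 5**
Reactants: 8 the isopropenyl cyclohexenyl acetate
Product: 11 2-[4-(ethoxycarbonyl)-6-(tert-butyldimethylsilyloxy)-4-methyl-5-(prop-1-en-2-yl)cyclohex-2-en-1-yl]acetic acid (C8=C9 alkene; 7β-CH2CO2H; 6β-OTBS; 5β-isopropenyl; 10β-methyl; 10α-CO2Et), via silyl ketene acetal 9 (not isolated), via trimethylsilyl ester 10 (not isolated)
Conditions: LiN(iPr)2, Me3SiCl/Et3N (internal quench), THF, −78 °C; then rt → 60 °C; aq. HCl
Reagents that add atoms: none
Why: Ireland–Claisen rearrangement: the ketene acetal of the only enolisable ester (the C10 ester has no α-hydrogen) rearranges suprafacially across C9–C8=C7, so the β C9–O bond is traded for a β C7–C11 bond (C7 set by chirality transfer) and the alkene moves to C8=C9.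

**Step 6**
Reactants: 11 the cyclohexenylacetic acid ester
Product: 12 2-[6-(tert-butyldimethylsilyloxy)-4-(hydroxymethyl)-4-methyl-5-(prop-1-en-2-yl)cyclohex-2-en-1-yl]acetic acid (10α-CH2OH; other centres as in 11)
Conditions: LiEt3BH (3.5 equiv), THF, 0 °C → rt; aq. HCl
Reagents that add atoms: none
Why: LiEt3BH reduces the hindered neopentyl ethyl ester to the primary alcohol while the C12 acid sits in the flask as its unreactive lithium carboxylate (chemoselective hydride reduction).

**Step 7**
Reactants: 12 the hydroxy acid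
Product: 14 cis-fused 8β,12-lactone 4-(tert-butyldimethylsilyloxy)-7-hydroxy-6-(hydroxymethyl)-6-methyl-5-(prop-1-en-2-yl)hexahydro-1-benzofuran-2(3H)-one (7β-C11; 8β-O; 9α-OH; 10α-CH2OH; 10β-methyl; 5β-isopropenyl; 6β-OTBS), via epoxy acid 13 (not isolated)
Conditions: VO(acac)2 (5 mol %), tBuOOH, CH2Cl2, 0 °C → rt; then camphorsulfonic acid (10 mol %)
Reagents that add atoms: tert-butyl hydroperoxide, CC(C)(C)OO
Why: Hydroxyl-directed vanadium-catalysed epoxidation: the homoallylic C10 CH2OH on the α face delivers oxygen to the α face of C8=C9 (the isopropenyl group is directed far less well), and the β-oriented acid then opens the epoxide at C8 in a 5-exo anti fashion, setting 8β-O (cis-lactone) and 9α-OH.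

**Step 8**
Reactants: 14 the lactone diol
Product: 15 the 10α-formyl lactone (C1 aldehyde; 9α-OH free; other centres as in 14)
Conditions: TEMPO (10 mol %), PhI(OAc)2, CH2Cl2, rt
Reagents that add atoms: none
Why: The TEMPO/PhI(OAc)2 oxidation is selective for the primary alcohol over the hindered secondary C9 hydroxyl and stops at the aldehyde, which cannot enolise (quaternary C10).

**Step 9**
Reactants: 15 the β-hydroxy aldehyde
Product: 17 the 10α-[(R)-oxiran-2-yl] lactone with 9α-OSiMe3 and 6β-OTBS, via silyl ether aldehyde 16 (not isolated)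
Conditions: 1-(trimethylsilyl)imidazole, CH2Cl2, rt; then trimethylsulfonium iodide/KN(SiMe3)2, THF, −20 → 0 °C
Reagents that add atoms: 1-(trimethylsilyl)imidazole, C[Si](C)(C)n1ccnc1; trimethylsulfonium iodide, C[S+](C)C.[I-]
Why: After silylation of the C9 hydroxyl in the flask (blocks retro-aldol cleavage), Corey–Chaykovsky methylene transfer gives the terminal epoxide; Felkin–Anh addition anti to the C10–C9 bond (the best acceptor, bearing the silyloxy group) and past the small C10 methyl sets C1 as R.

**Step 10**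
Reactants: 17 the epoxy lactone
Product: 20 the α-methylene lactone (C11=C13; 9α-OSiMe3; 6β-OTBS; (1R)-oxirane), via Mannich base 18 (not isolated), via ammonium iodide 19 (not isolated)
Conditions: LiN(iPr)2, THF, −78 °C; Eschenmoser's salt, −78 °C → rt; MeI; aq. NaHCO3
Reagents that add atoms: N,N-dimethylmethyleneiminium iodide (Eschenmoser's salt), C=[N+](C)C.[I-]
Why: Lactone enolate Mannich reaction, N-methylation and Hofmann-type elimination install the exocyclic alkene; the lactone α-CH2 is the only acidic site, and the oxirane and silyl ethers tolerate the amide base at −78 °C.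

**Step 11**
Reactants: 20 the bis-silyl ether
Product: 21 the 6β,9α-diol (α-methylene cis-lactone; 5β-isopropenyl; 10α-(R)-oxiranyl)
Conditions: HF·pyridine, pyridine, THF, 0 °C → rt
Reagents that add atoms: none
Why: Buffered HF·pyridine cleaves both silyl ethers (Si–F bond formation) under conditions mild enough for the oxirane and the methylene lactone, and the acidic medium avoids lactone migration to O6.

**Step 12**
Reactants: 21 the diol
Product: 22 the 6β,9α-bis-angelate with 5β-isopropenyl
Conditions: angelic acid, 2,4,6-trichlorobenzoyl chloride, Et3N, toluene, rt; then 21, 80 °C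
Reagents that add atoms: angelic acid ((Z)-2-methylbut-2-enoic acid), C/C=C(/C)C(=O)O
Why: Yamaguchi-type acylation through the mixed anhydride, run without DMAP, esterifies both hindered secondary alcohols and keeps the Z geometry of the angelate.

**Step 13**
Reactants: 22 the bis-angelate
Product: 24 the target CNP0291490.2, via allylic alcohol 23 (not isolated)
Conditions: SeO2 (20 mol %), tBuOOH, CH2Cl2, rt; then Dess–Martin periodinane, NaHCO3
Reagents that add atoms: tert-butyl hydroperoxide, CC(C)(C)OO
Why: Riley-type allylic oxidation (ene reaction then [2,3]-shift) attacks only the electron-rich 1,1-disubstituted alkene at its methyl group, and Dess–Martin oxidation of the allylic alcohol completes the 2-substituted acrolein; the oxirane, the conjugated angelates and the methylene lactone are inert.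

**Compound list**

1 | methylglyoxal | CC(=O)C=O | starting material
2 | ethyl 2-(triphenylphosphoranylidene)propanoate | CCOC(=O)C(C)=P(c1ccccc1)(c1ccccc1)c1ccccc1 | starting material
3 | ethyl (E)-2-methyl-4-oxopent-2-enoate | CCOC(=O)/C(C)=C/C(C)=O | intermediate
4 | (1E,3E)-buta-1,3-diene-1,4-diyl diacetate | CC(=O)O/C=C/C=C/OC(C)=O | starting material
5 | potassium (1E,3E)-4-acetoxybuta-1,3-dien-1-olate | CC(=O)O/C=C/C=C/[O-].[K+] | intermediate
6 | (1E,3E)-4-(tert-butyldimethylsilyloxy)buta-1,3-dien-1-yl acetate | CC(=O)O/C=C/C=C/O[Si](C)(C)C(C)(C)C | intermediate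
7 | Diels–Alder adduct (5β-acetyl, 6β-OTBS, 9β-OAc, 10β-Me, 10α-CO2Et, C7=C8) | C1=C[C@@H](O[Si](C)(C)C(C)(C)C)[C@@H](C(C)=O)[C@](C)(C(=O)OCC)[C@H]1OC(C)=O | intermediate
8 | 5β-isopropenyl analogue of 7 | C1=C[C@@H](O[Si](C)(C)C(C)(C)C)[C@@H](C(C)=C)[C@](C)(C(=O)OCC)[C@H]1OC(C)=O | intermediate
9 | O-trimethylsilyl ketene acetal of the C9 acetate of 8 | C1=C[C@@H](O[Si](C)(C)C(C)(C)C)[C@@H](C(C)=C)[C@](C)(C(=O)OCC)[C@H]1OC(=C)O[Si](C)(C)C | intermediate
10 | trimethylsilyl ester of 11 | C1=C[C@@H](CC(=O)O[Si](C)(C)C)[C@@H](O[Si](C)(C)C(C)(C)C)[C@@H](C(C)=C)[C@]1(C)C(=O)OCC | intermediate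
11 | C8=C9 acid (7β-CH2CO2H, 6β-OTBS, 5β-isopropenyl, 10β-Me, 10α-CO2Et) | C1=C[C@@H](CC(=O)O)[C@@H](O[Si](C)(C)C(C)(C)C)[C@@H](C(C)=C)[C@]1(C)C(=O)OCC | intermediate
12 | hydroxy acid (10α-CH2OH) | C1=C[C@@H](CC(=O)O)[C@@H](O[Si](C)(C)C(C)(C)C)[C@@H](C(C)=C)[C@]1(C)CO | intermediate
13 | 8α,9α-epoxide of 12 | OC(=O)C[C@@H]1[C@H]2O[C@H]2[C@@](C)(CO)[C@H](C(C)=C)[C@@H]1O[Si](C)(C)C(C)(C)C | intermediate
14 | cis-8β,12-lactone, 9α-OH, 10α-CH2OH, 6β-OTBS | C1C(=O)O[C@H]2[C@@H]1[C@@H](O[Si](C)(C)C(C)(C)C)[C@@H](C(C)=C)[C@](C)(CO)[C@@H]2O | intermediate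
15 | 10α-formyl lactone, 9α-OH | C1C(=O)O[C@H]2[C@@H]1[C@@H](O[Si](C)(C)C(C)(C)C)[C@@H](C(C)=C)[C@](C)(C=O)[C@@H]2O | intermediate
16 | 9α-O-trimethylsilyl ether of 15 | C1C(=O)O[C@H]2[C@@H]1[C@@H](O[Si](C)(C)C(C)(C)C)[C@@H](C(C)=C)[C@](C)(C=O)[C@@H]2O[Si](C)(C)C | intermediate
17 | 10α-[(R)-oxiran-2-yl] lactone, 9α-OSiMe3, 6β-OTBS | C1C(=O)O[C@H]2[C@@H]1[C@@H](O[Si](C)(C)C(C)(C)C)[C@@H](C(C)=C)[C@](C)([C@@H]1CO1)[C@@H]2O[Si](C)(C)C | intermediate
18 | 11-(dimethylaminomethyl) lactone (C11 epimers) | CN(C)CC1C(=O)O[C@H]2[C@@H]1[C@@H](O[Si](C)(C)C(C)(C)C)[C@@H](C(C)=C)[C@](C)([C@@H]1CO1)[C@@H]2O[Si](C)(C)C | intermediate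
19 | trimethylammonium iodide of 18 | C[N+](C)(C)CC1C(=O)O[C@H]2[C@@H]1[C@@H](O[Si](C)(C)C(C)(C)C)[C@@H](C(C)=C)[C@](C)([C@@H]1CO1)[C@@H]2O[Si](C)(C)C.[I-] | intermediate
20 | α-methylene lactone, 9α-OSiMe3, 6β-OTBS | C=C1C(=O)O[C@H]2[C@@H]1[C@@H](O[Si](C)(C)C(C)(C)C)[C@@H](C(C)=C)[C@](C)([C@@H]1CO1)[C@@H]2O[Si](C)(C)C | intermediate
21 | 6β,9α-diol | C=C1C(=O)O[C@H]2[C@@H]1[C@@H](O)[C@@H](C(C)=C)[C@](C)([C@@H]1CO1)[C@@H]2O | intermediate
22 | 6β,9α-bis-angelate, 5β-isopropenyl | C=C1C(=O)O[C@H]2[C@@H]1[C@@H](OC(=O)/C(C)=C\C)[C@@H](C(C)=C)[C@](C)([C@@H]1CO1)[C@@H]2OC(=O)/C(C)=C\C | intermediate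
23 | C15 allylic alcohol of 22 | C=C1C(=O)O[C@H]2[C@@H]1[C@@H](OC(=O)/C(C)=C\C)[C@@H](C(=C)CO)[C@](C)([C@@H]1CO1)[C@@H]2OC(=O)/C(C)=C\C | intermediate
24 | CNP0291490.2 | C=C1C(=O)O[C@H]2[C@@H]1[C@@H](OC(=O)/C(C)=C\C)[C@@H](C(=C)C=O)[C@](C)([C@@H]1CO1)[C@@H]2OC(=O)/C(C)=C\C | target

**Step count and risks**

Total steps: 13. Longest linear sequence: 12 steps (step 1 or step 2, then steps 3–13).

The three steps most likely to fail:

Step 3, the new cycloaddition. The enone is trisubstituted and hindered; the primary amine can be acetylated by the enol acetate; a dienamine formed through the C10 methyl could scramble the alkene geometry; the silyl dienol ether is acid-sensitive; and the sense of enantioinduction is to be established on the first run. The fallback sets out from 3 and 6 and comes back at 7. It drops covalent amine catalysis for chiral Lewis-acid activation: a Diels–Alder reaction under Corey's triflimide-activated o-tolyl oxazaborolidine (the enantiomer that leads to 7) in CH2Cl2 at −78 °C, with the boron cation bound to the ketone. This catalyst class is documented for endo-selective cycloadditions of acyclic enones and trisubstituted dienophiles with 1-silyloxy dienes. This fallback makes no new compound (F0).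

Step 9, the configuration at C1. The Felkin–Anh preference at the neopentyl aldehyde may be weak or reversed, because C5 and C9 are similar in size and a 1,3-polar effect of the C9 oxygen opposes it. The fallback sets out from 11 and comes back at 17, and sets C1 by reagent control. ICH2Cl/MeLi·LiBr (−78 °C) converts the C10 ester, beside the lithium carboxylate, into the chloromethyl ketone acid F1. (R)-Me-CBS oxazaborolidine with catecholborane reduces it to the (1R)-chlorohydrin acid F2. VO(acac)2/tBuOOH then camphorsulfonic acid, now directed by the C1 hydroxyl, gives the chlorohydrin hydroxy lactone F3. NaH in THF closes the oxirane to the epoxy alcohol F4, and 1-(trimethylsilyl)imidazole gives 17.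

Step 12, the double angeloylation. Both hydroxyls are axial and hindered (C9 is neopentyl); forcing conditions risk Z→E isomerisation to tiglates and chloride opening of the oxirane. The fallback sets out from 21 and comes back at 22, building the Z-alkene on the ester. DCC/DMAP esterification with the small 2-[bis(2,2,2-trifluoroethoxy)phosphoryl]propanoic acid gives the bis-phosphonate diester F5. KN(SiMe3)2/18-crown-6 and acetaldehyde at −78 °C (Still–Gennari olefination, Z-selective) then give 22.

**Further compounds**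

F0 | step 3 | none | none
F1 | step 9 | chloromethyl ketone acid (C10–C(=O)CH2Cl in place of the ester of 11) | C1=C[C@@H](CC(=O)O)[C@@H](O[Si](C)(C)C(C)(C)C)[C@@H](C(C)=C)[C@]1(C)C(=O)CCl
F2 | step 9 | (1R)-chlorohydrin acid | C1=C[C@@H](CC(=O)O)[C@@H](O[Si](C)(C)C(C)(C)C)[C@@H](C(C)=C)[C@]1(C)[C@@H](O)CCl
F3 | step 9 | chlorohydrin hydroxy lactone (cis-8β,12-lactone, 9α-OH) | C1C(=O)O[C@H]2[C@@H]1[C@@H](O[Si](C)(C)C(C)(C)C)[C@@H](C(C)=C)[C@](C)([C@@H](O)CCl)[C@@H]2O
F4 | step 9 | epoxy alcohol (9α-OH analogue of 17) | C1C(=O)O[C@H]2[C@@H]1[C@@H](O[Si](C)(C)C(C)(C)C)[C@@H](C(C)=C)[C@](C)([C@@H]1CO1)[C@@H]2O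
F5 | step 12 | 6β,9α-bis{2-[bis(2,2,2-trifluoroethoxy)phosphoryl]propanoate} of 21 | C=C1C(=O)O[C@H]2[C@@H]1[C@@H](OC(=O)C(C)P(=O)(OCC(F)(F)F)OCC(F)(F)F)[C@@H](C(C)=C)[C@](C)([C@@H]1CO1)[C@@H]2OC(=O)C(C)P(=O)(OCC(F)(F)F)OCC(F)(F)F
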